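**Assumption:** the commercial chiral starting material is (R)-(−)-carvone (spearmint). The 2,4-dimethoxyphenyl groups and the acetal are masked resorcinol and formyl units, removed in the last step.

## Retrosynthetic overview
1. Target (15) comes from global O-demethylation and acetal cleavage of aryl ketone 14, which is made by adding 2,4-dimethoxyphenyllithium to the Weinreb amide 12.
2. Amide 12 comes from enone 10 by tosylhydrazone/catecholborane reduction. This removes the ring C=O and moves the alkene to the methyl-bearing carbon.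
3. Enone 10 comes from two photostimulated S_RN1 arylations of the carvone-derived Weinreb amide 4: γ-arylation with ArC, then α′-arylation with ArA.
4. Amide 4 comes from carvone by converting the isopropenyl group to acetyl, then CO2H, then the amide. No carbocycle is formed; the carvone ring carries the chirality. The C5 carbon of carvone, which becomes C4 of the target, is the only stereocentre from the pool and directs both aryl groups trans to it.

## Route

**Step 1**
Reactants: 1, (R)-carvone
Product: 2, (5R)-5-acetyl-2-methylcyclohex-2-en-1-one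
Conditions: O3 (1.0 equiv), CH2Cl2/MeOH 4:1, −78 °C; then Me2S, −78 °C → rt
Reagents that add atoms: ozone, [O-][O+]=O (supplies the ketone O)
Why: Ozonolysis (Criegee) attacks the electron-rich isopropenyl group much faster than the electron-poor enone alkene, and the stereocentre is untouched.

**Step 2**
Reactants: 2
Product: 3, (1R)-4-methyl-5-oxocyclohex-3-ene-1-carboxylic acid
Conditions: NaOCl (aq., 4 equiv), NaOH (0.2 equiv), dioxane/H2O, 0 °C → rt; then 1 M HCl
Reagents that add atoms: sodium hydroxide/water, [Na+].[OH-] (oxygen of the new CO2H)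
Why: Haloform reaction converts the methyl ketone to the acid; each halogenation of CH3 accelerates the next, so it outruns epimerisation at the tertiary α-carbon.

**Step 3**
Reactants: 3
Product: 4, (1R)-N-methoxy-N,4-dimethyl-5-oxocyclohex-3-ene-1-carboxamide (Weinreb amide)
Conditions: CDI (1.2 equiv), CH2Cl2, 0 °C → rt, 1 h; then MeNH(OMe)·HCl (1.5 equiv), rt, 12 h
Reagents that add atoms: N,O-dimethylhydroxylamine hydrochloride, CONC.Cl
Why: CDI activation followed by aminolysis gives a neutral, non-enolisable carboxyl surrogate that tolerates the later base/photochemical steps and later adds ArLi once.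

**Step 4**
Reactants: 4; 5, 1-iodo-2,4-dimethoxybenzene
Product: 6, enone with the 2,4-dimethoxyphenyl at C4 (γ), trans to the C5 amide
Conditions: t-BuOK (2.5 equiv), DMSO, 365 nm LEDs, 25 °C, 3 h (ArI 1.0 equiv)
Reagents that add atoms: none
Why: Proposed new method: photostimulated S_RN1 γ-arylation. Photoinduced electron transfer from the thermodynamic K-dienolate to ArI gives ArI•⁻, then Ar• + I⁻; Ar• couples at the unhindered γ-terminus (the α-terminus carries Me) and the resulting radical anion reduces the next ArI to carry the chain; the nearest known reaction is the Bunnett–Rossi photostimulated S_RN1 α-arylation of ketone enolates. The benzylic γ-H equilibrates under the basic conditions, so the aryl ends up trans to the C5 substituent.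

**Step 5**
Reactants: 7, 2,4-dimethoxybenzaldehyde
Product: 8, 5-iodo-2,4-dimethoxybenzaldehyde
Conditions: NIS (1.1 equiv), MeCN, TFA (0.1 equiv), 25 °C, 4 h
Reagents that add atoms: N-iodosuccinimide, O=C1CCC(=O)N1I
Why: Electrophilic aromatic iodination occurs at C5, which is para to 2-OMe and ortho to 4-OMe.

**Step 6**
Reactants: 8
Product: 9, 1-(dimethoxymethyl)-5-iodo-2,4-dimethoxybenzene
Conditions: HC(OMe)3 (3 equiv), MeOH, TsOH·H2O (0.02 equiv), 25 °C, 1 h; quench with Et3N before concentration
Reagents that add atoms: trimethyl orthoformate, COC(OC)OC (two OMe retained)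
Why: Acetalisation masks the aldehyde, which would otherwise undergo aldol reaction with the enolate in step 7 and form a hydrazone in step 8.

**Step 7**
Reactants: 6; 9
Product: 10, enone with the acetal-bearing aryl (ArA) at C6 (α′), trans to the C5 amide and cis to the C4 aryl
Conditions: KHMDS (1.2 equiv), THF, −78 °C, 20 min; add 9 (1.5 equiv) in DMSO; 365 nm LEDs, −20 → 25 °C, 4 h
Reagents that add atoms: none
Why: S_RN1 arylation of the kinetic potassium cross-conjugated enolate is a known reaction type, and α-epimerisation places the new aryl equatorial, trans to C5 and 1,3-cis to the C4 aryl.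

**Step 8**
Reactants: 10
Product: 11, tosylhydrazone of 10
Conditions: TsNHNH2 (1.5 equiv), MeOH, 60 °C, 24 h, 4 Å MS (no acid catalyst, to protect the acetal)
Reagents that add atoms: p-toluenesulfonyl hydrazide, Cc1ccc(cc1)S(=O)(=O)NN
Why: Condensation of the ketone with the sulfonylhydrazide gives the α,β-unsaturated tosylhydrazone.

**Step 9**
Reactants: 11
Product: 12, 2-[5-(dimethoxymethyl)-2,4-dimethoxyphenyl]-6-(2,4-dimethoxyphenyl)-N-methoxy-N,4-dimethylcyclohex-3-ene-1-carboxamide
Conditions: catecholborane (4 equiv), CHCl3, 0 °C, 2 h; then NaOAc·3H2O (5 equiv), reflux, 1 h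
Reagents that add atoms: none (catecholborane delivers only H)
Why: Kabalka reduction: hydride reduction of C=N and loss of sulfinate give an allylic diazene, which loses N2 by retro-ene transposition. This converts C=O to CH= and moves the alkene to the methyl-bearing carbon, giving the target's C(Me)=CH–CH(ArA) unit with the three sp3 stereocentres unchanged.

**Step 10**
Reactants: 12; 13, 1-bromo-2,4-dimethoxybenzene (converted to ArLi in situ)
Product: 14, protected aryl ketone
Conditions: 13 (1.5 equiv) + n-BuLi (1.5 equiv), THF, −78 °C, 30 min; add 12, −78 → 0 °C, 2 h; aq. NH4Cl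
Reagents that add atoms: none (aryl comes from 13)
Why: Weinreb ketone synthesis stops at the aryl ketone through the stable chelated tetrahedral intermediate, and the α-stereocentre is never enolised. The all-equatorial, all-trans arrangement is the thermodynamic one anyway.

**Step 11**
Reactants: 14
Product: 15, target
Conditions: BBr3 (12 equiv), CH2Cl2, −78 → 0 °C, 4 h; then aq. NaHCO3, then 1 M HCl
Reagents that add atoms: water (work-up), O (carbonyl O of the CHO)
Why: BBr3 cleaves all six aryl methyl ethers and the acetal, leaving the chelated ortho-hydroxy aryl ketone and aldehyde intact, and the stereocentres are not affected.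

## Compound list
1 | (R)-carvone, (5R)-2-methyl-5-(prop-1-en-2-yl)cyclohex-2-en-1-one | CC1=CC[C@H](CC1=O)C(C)=C | starting material
2 | (5R)-5-acetyl-2-methylcyclohex-2-en-1-one | CC1=CC[C@H](CC1=O)C(C)=O | intermediate
3 | (1R)-4-methyl-5-oxocyclohex-3-ene-1-carboxylic acid | CC1=CC[C@H](CC1=O)C(O)=O | intermediate
4 | (1R)-N-methoxy-N,4-dimethyl-5-oxocyclohex-3-ene-1-carboxamide | CC1=CC[C@H](CC1=O)C(=O)N(C)OC | intermediate
5 | 1-iodo-2,4-dimethoxybenzene | COc1ccc(I)c(OC)c1 | starting material
6 | 2-(2,4-dimethoxyphenyl)-N-methoxy-N,4-dimethyl-5-oxocyclohex-3-ene-1-carboxamide, 1,2-trans, 1S | CC1=C[C@H](c2ccc(OC)cc2OC)[C@@H](C(=O)N(C)OC)CC1=O | intermediate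
7 | 2,4-dimethoxybenzaldehyde | COc1ccc(C=O)c(OC)c1 | starting material
8 | 5-iodo-2,4-dimethoxybenzaldehyde | O=Cc1cc(I)c(OC)cc1OC | intermediate
9 | 1-(dimethoxymethyl)-5-iodo-2,4-dimethoxybenzene | COC(OC)c1cc(I)c(OC)cc1OC | intermediate
10 | 6-[5-(dimethoxymethyl)-2,4-dimethoxyphenyl]-2-(2,4-dimethoxyphenyl)-N-methoxy-N,4-dimethyl-5-oxocyclohex-3-ene-1-carboxamide (1,2-trans, 1,6-trans) | CC1=C[C@H](c2ccc(OC)cc2OC)[C@@H](C(=O)N(C)OC)[C@H](c3cc(C(OC)OC)c(OC)cc3OC)C1=O | intermediate
11 | tosylhydrazone of 10 | CC1=C[C@H](c2ccc(OC)cc2OC)[C@@H](C(=O)N(C)OC)[C@H](c3cc(C(OC)OC)c(OC)cc3OC)C1=NNS(=O)(=O)c4ccc(C)cc4 | intermediate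
12 | 2-[5-(dimethoxymethyl)-2,4-dimethoxyphenyl]-6-(2,4-dimethoxyphenyl)-N-methoxy-N,4-dimethylcyclohex-3-ene-1-carboxamide | CC1=C[C@@H](c2cc(C(OC)OC)c(OC)cc2OC)[C@H](C(=O)N(C)OC)[C@@H](c2ccc(OC)cc2OC)C1 | intermediate
13 | 1-bromo-2,4-dimethoxybenzene | COc1ccc(Br)c(OC)c1 | starting material
14 | (2,4-dimethoxyphenyl){2-[5-(dimethoxymethyl)-2,4-dimethoxyphenyl]-6-(2,4-dimethoxyphenyl)-4-methylcyclohex-3-en-1-yl}methanone | CC1=C[C@@H](c2cc(C(OC)OC)c(OC)cc2OC)[C@H](C(=O)c2ccc(OC)cc2OC)[C@@H](c2ccc(OC)cc2OC)C1 | intermediate
15 | 5-[(1R,5S,6R)-6-(2,4-dihydroxybenzoyl)-5-(2,4-dihydroxyphenyl)-3-methylcyclohex-2-en-1-yl]-2,4-dihydroxybenzaldehyde | CC1=C[C@@H](c2cc(C=O)c(O)cc2O)[C@H](C(=O)c2ccc(O)cc2O)[C@@H](c2ccc(O)cc2O)C1 | target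

## Totals
**Total steps:** 11. **Longest linear sequence:** 9 (steps 1, 2, 3, 4, 7, 8, 9, 10, 11).

## Three steps most likely to fail
1. **Step 4 (proposed new γ-arylation).** The S_RN1 chain may stop, or arylate at the α-carbon carrying Me or twice at γ. Fallback: Pd-catalysed γ-arylation of the deconjugated (β,γ) enone dienolate of 4 with 1-bromo-2,4-dimethoxybenzene (Pd/P(t-Bu)3, NaOt-Bu, toluene), which is known chemistry and uses a two-electron organometallic pathway instead of a radical chain.
2. **Step 7 (α′-arylation).** The γ-benzylic H of 6 may compete with the α′-CH2 for deprotonation, and the hindered acetal-bearing aryl iodide couples poorly. Fallback: Pd-catalysed ketone α-arylation (Pd/Q-Phos, NaOt-Bu) of 6 using the corresponding aryl bromide of the acetal (from commercial 5-bromo-2,4-dimethoxybenzaldehyde).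
3. **Step 9 (alkene-transposing deoxygenation).** The hindered 2,6-disubstituted hydrazone may form or reduce poorly, or catecholborane may attack the acetal or amide. Fallback: L-Selectride 1,4-reduction with PhNTf2 trapping to the C1(OTf)=C2(Me) enol triflate, then Pd(OAc)2/PPh3, HCO2H/Et3N reduction, which gives the same trisubstituted alkene without a diazene.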